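**Retrosynthetic overview**
1. Target 15 ⇒ diol lactone 13 by loss of water across C3–C4 and removal of two MOM groups.
2. 13 ⇒ enol cinnamate 11: one enantioselective copper–boryl conjugate addition/aldol lactonisation makes C3–C4 and the carbinol centre (C–B then C–OH).
3. 11 ⇒ diketone enolate 10 (from chalcone epoxide 5) + cinnamoyl chloride 9, forming the O1–C2 ester bond.
4. 5 ⇒ chalcone 3 ⇒ ketone 1 + aldehyde 2; 9 ⇒ aldehyde 6 + malonic acid 7.
5. Only one ring (the butenolide): O1–C2 acylation first, C3–C4 aldol closure second, C3=C4 dehydration last.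

Assumption: the presumed biosynthesis is taken as O-acylation of the enol of a tyrosine-derived 1,3-diarylpropane-1,2-dione by a C6–C3 cinnamoyl/β-hydroxyacyl thioester, then C3–C4 aldol closure and dehydration to the butenolide.
Assumption: the ligand enantiomer named in step 6 is taken to give Re-face borylation at the cinnamate β-carbon; its mirror image is used if the first run (chiral HPLC of 13) shows the opposite sense.

Step 1
Reactants: 1 1-(3-bromo-4-hydroxyphenyl)ethan-1-one; 2 3-bromo-4-hydroxybenzaldehyde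
Product: 3 (E)-1,3-bis(3-bromo-4-hydroxyphenyl)prop-2-en-1-one
Conditions: HCl (g)-saturated EtOH, 0 °C → rt
Reagents that add atoms: none
Why: Acid-catalysed Claisen–Schmidt aldol condensation tolerates free phenols (no deactivating phenoxides) and dehydrates to the conjugated E-enone.

Step 2
Reactants: 3 (E)-1,3-bis(3-bromo-4-hydroxyphenyl)prop-2-en-1-one
Product: 4 (E)-1,3-bis[3-bromo-4-(methoxymethoxy)phenyl]prop-2-en-1-one
Conditions: MOMCl (2.5 equiv), K2CO3 (4 equiv), acetone, 0 °C → rt
Reagents that add atoms: chloromethyl methyl ether (MOMCl), COCCl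
Why: Williamson-type O-alkylation of the two acidic bromophenols gives base-stable acetals that the closing mild-acid step removes.

Step 3
Reactants: 4 (E)-1,3-bis[3-bromo-4-(methoxymethoxy)phenyl]prop-2-en-1-one
Product: 5 racemic trans-{3-[3-bromo-4-(methoxymethoxy)phenyl]oxiran-2-yl}[3-bromo-4-(methoxymethoxy)phenyl]methanone
Conditions: 30% aq H2O2 (3 equiv), 2 M NaOH (0.3 equiv), MeOH/THF, 0 °C → rt
Reagents that add atoms: hydrogen peroxide, OO
Why: Weitz–Scheffer nucleophilic epoxidation of the enone gives the trans epoxide, whose two (racemic) centres are erased in step 5.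

Step 4
Reactants: 6 3,5-dibromo-4-methoxybenzaldehyde; 7 malonic acid
Product: 8 (E)-3-(3,5-dibromo-4-methoxyphenyl)prop-2-enoic acid
Conditions: pyridine, piperidine (0.1 equiv), 100 °C; aq HCl work-up
Reagents that add atoms: none
Why: Knoevenagel–Doebner condensation with decarboxylation gives the E-cinnamic acid.

Step 5
Reactants: 5 racemic trans-epoxy ketone; 8 (E)-3-(3,5-dibromo-4-methoxyphenyl)prop-2-enoic acid
Product: 11 (Z)-1,3-bis[3-bromo-4-(methoxymethoxy)phenyl]-3-oxoprop-1-en-2-yl (E)-3-(3,5-dibromo-4-methoxyphenyl)prop-2-enoate, via acid chloride 9 (not isolated), via potassium enolate 10 (not isolated)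
Conditions: (a) 8 (1.1 equiv), (COCl)2 (1.2 equiv), DMF (cat.), CH2Cl2, 0 °C → rt, evaporate from toluene; (b) 5, KOtBu (1.05 equiv), THF, 0 °C → rt; then 9, −20 °C → rt
Reagents that add atoms: oxalyl chloride, O=C(Cl)C(Cl)=O (Cl of intermediate 9 only); potassium tert-butoxide, CC(C)(C)[O-].[K+] (K of intermediate 10 only)
Why: Base-induced isomerisation of the α,β-epoxy ketone (α-deprotonation with E1cB-type opening of the benzylic C–O bond) gives the 1,2-diketone enolate, which settles in the less hindered Z form and is O-acylated by the acid chloride, making the O1–C2 bond of the future ring.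

Step 6
Reactants: 11 (Z)-enol (E)-cinnamate
Product: 13 3-[(R)-(3,5-dibromo-4-methoxyphenyl)(hydroxy)methyl]-4-[3-bromo-4-(methoxymethoxy)phenyl]-5-{(Z)-[3-bromo-4-(methoxymethoxy)phenyl]methylidene}-4-hydroxyoxolan-2-one (C3/C4 diastereomer mixture), via bis-boryl aldol lactone 12 (not isolated)
Conditions: CuCl (5 mol %), (S)-1-[(RP)-2-(diphenylphosphino)ferrocenyl]ethyldicyclohexylphosphine (6 mol %), NaOtBu (10 mol %), B2pin2 (1.2 equiv), THF, 0 °C → rt; then NaBO3·4H2O (5 equiv), THF/H2O, 0 °C → rt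
Reagents that add atoms: bis(pinacolato)diboron, CC1(C)OB(OC1(C)C)B1OC(C)(C)C(C)(C)O1 (boron and pinacol atoms of intermediate 12 only); sodium perborate tetrahydrate, [Na+].[Na+].O[B-]1(O)OO[B-](O)(O)OO1.O.O.O.O.O.O (hydroxyl O of the carbinol in 13)
Why: Proposed new method: the ligated copper–boryl species adds boron to the Re face of the benzylic β-carbon of the activated enol-ester cinnamate (the trisubstituted α-acyloxy enone being the poorer, captodative acceptor), the copper enolate closes 5-exo onto the tethered aryl ketone through the ester oxygen, B2pin2 borylates the aldolate to turn the catalyst over, and perborate then replaces boron by OH with retention, so the ligand alone sets the carbinol centre while the C3/C4 centres are removed in step 7; the closest known reactions are copper-catalysed enantioselective β-borylation of cinnamates and copper-catalysed reductive or borylative aldol cyclisations of ester-tethered enoate–ketones to β-hydroxy lactones.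

Step 7
Reactants: 13 diol lactone
Product: 15 (5Z)-4-(3-bromo-4-hydroxyphenyl)-5-[(3-bromo-4-hydroxyphenyl)methylidene]-3-[(S)-(3,5-dibromo-4-methoxyphenyl)(hydroxy)methyl]furan-2(5H)-one, via MOM-protected butenolide carbinol 14 (not isolated)
Conditions: NaHSO4·SiO2, CH2Cl2, rt
Reagents that add atoms: none
Why: E1 ionisation of the tertiary, benzylic and enol-ether-allylic C4–OH and loss of the acidic C3–H give the fully conjugated (Z)-butenolide, the same solid acid hydrolyses the two aryl MOM acetals, and the secondary carbinol next to the electron-poor dibromoanisyl ring is not ionised under these mild heterogeneous conditions.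

Descriptor note: the carbinol geometry is unchanged from 12 to 15. The label is R in 12 and 13 (aryl outranks the sp3 ring carbon) and S in 14 and 15 (the sp2 ring carbon outranks aryl).

**Compound list**
1 | 1-(3-bromo-4-hydroxyphenyl)ethan-1-one | CC(=O)c1ccc(O)c(Br)c1 | starting material
2 | 3-bromo-4-hydroxybenzaldehyde | O=Cc1ccc(O)c(Br)c1 | starting material
3 | (E)-1,3-bis(3-bromo-4-hydroxyphenyl)prop-2-en-1-one | O=C(/C=C/c1ccc(O)c(Br)c1)c1ccc(O)c(Br)c1 | intermediate
4 | (E)-1,3-bis[3-bromo-4-(methoxymethoxy)phenyl]prop-2-en-1-one | O=C(/C=C/c1ccc(OCOC)c(Br)c1)c1ccc(OCOC)c(Br)c1 | intermediate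
5 | racemic trans-{3-[3-bromo-4-(methoxymethoxy)phenyl]oxiran-2-yl}[3-bromo-4-(methoxymethoxy)phenyl]methanone (2S,3R enantiomer drawn for the racemate) | O=C(c1ccc(OCOC)c(Br)c1)[C@H]2O[C@@H]2c3ccc(OCOC)c(Br)c3 | intermediate
6 | 3,5-dibromo-4-methoxybenzaldehyde | COc1c(Br)cc(C=O)cc1Br | starting material
7 | malonic acid | OC(=O)CC(=O)O | starting material
8 | (E)-3-(3,5-dibromo-4-methoxyphenyl)prop-2-enoic acid | COc1c(Br)cc(/C=C/C(=O)O)cc1Br | intermediate
9 | (E)-3-(3,5-dibromo-4-methoxyphenyl)prop-2-enoyl chloride | COc1c(Br)cc(/C=C/C(=O)Cl)cc1Br | intermediate (not isolated)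
10 | potassium (Z)-1,3-bis[3-bromo-4-(methoxymethoxy)phenyl]-3-oxoprop-1-en-2-olate | [K+].[O-]/C(=C\c1ccc(OCOC)c(Br)c1)C(=O)c2ccc(OCOC)c(Br)c2 | intermediate (not isolated)
11 | (Z)-1,3-bis[3-bromo-4-(methoxymethoxy)phenyl]-3-oxoprop-1-en-2-yl (E)-3-(3,5-dibromo-4-methoxyphenyl)prop-2-enoate | COc1c(Br)cc(/C=C/C(=O)O/C(=C\c2ccc(OCOC)c(Br)c2)C(=O)c3ccc(OCOC)c(Br)c3)cc1Br | intermediate
12 | 4-[3-bromo-4-(methoxymethoxy)phenyl]-5-{(Z)-[3-bromo-4-(methoxymethoxy)phenyl]methylidene}-3-[(R)-(3,5-dibromo-4-methoxyphenyl)(4,4,5,5-tetramethyl-1,3,2-dioxaborolan-2-yl)methyl]-4-[(4,4,5,5-tetramethyl-1,3,2-dioxaborolan-2-yl)oxy]oxolan-2-one (C3/C4 diastereomer mixture) | COc1c(Br)cc([C@H](B2OC(C)(C)C(C)(C)O2)C3C(=O)O/C(=C\c4ccc(OCOC)c(Br)c4)C3(OB5OC(C)(C)C(C)(C)O5)c6ccc(OCOC)c(Br)c6)cc1Br | intermediate (not isolated)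
13 | 3-[(R)-(3,5-dibromo-4-methoxyphenyl)(hydroxy)methyl]-4-[3-bromo-4-(methoxymethoxy)phenyl]-5-{(Z)-[3-bromo-4-(methoxymethoxy)phenyl]methylidene}-4-hydroxyoxolan-2-one (C3/C4 diastereomer mixture) | COc1c(Br)cc([C@H](O)C2C(=O)O/C(=C\c3ccc(OCOC)c(Br)c3)C2(O)c4ccc(OCOC)c(Br)c4)cc1Br | intermediate
14 | (5Z)-4-[3-bromo-4-(methoxymethoxy)phenyl]-5-{[3-bromo-4-(methoxymethoxy)phenyl]methylidene}-3-[(S)-(3,5-dibromo-4-methoxyphenyl)(hydroxy)methyl]furan-2(5H)-one | COc1c(Br)cc([C@H](O)C2=C(c3ccc(OCOC)c(Br)c3)/C(=C/c4ccc(OCOC)c(Br)c4)OC2=O)cc1Br | intermediate (not isolated)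
15 | (5Z)-4-(3-bromo-4-hydroxyphenyl)-5-[(3-bromo-4-hydroxyphenyl)methylidene]-3-[(S)-(3,5-dibromo-4-methoxyphenyl)(hydroxy)methyl]furan-2(5H)-one | COc1c(Br)cc([C@H](O)C2=C(c3ccc(O)c(Br)c3)/C(=C/c3ccc(O)c(Br)c3)OC2=O)cc1Br | target

**Totals**
Total step count: 7. Longest linear sequence: 6 (steps 1, 2, 3, 5, 6, 7).

**Three steps most likely to fail**

Step 6 is the most likely to fail. The copper–boryl species may attack the α-acyloxy enone or the ketone, the enol ester may be cleaved, or the ee may be low. The fallback sets out from 5 (with 6) and comes back at 14. Epoxide 5 is isomerised with aqueous NaOH in EtOH and acidified to the free enol (Z)-1,3-bis[3-bromo-4-(methoxymethoxy)phenyl]-2-hydroxyprop-2-en-1-one F1. Aldehyde 6 is homologated with tert-butyl diazoacetate and SnCl2 (cat.) to tert-butyl 3-(3,5-dibromo-4-methoxyphenyl)-3-oxopropanoate F2. Heating F1 with F2 in toluene at 110 °C goes through the aroylketene to the β-keto enol ester (Z)-1,3-bis[3-bromo-4-(methoxymethoxy)phenyl]-3-oxoprop-1-en-2-yl 3-(3,5-dibromo-4-methoxyphenyl)-3-oxopropanoate F3. Et3N in the same pot closes F3 by Knoevenagel condensation to the ketone (5Z)-4-[3-bromo-4-(methoxymethoxy)phenyl]-5-{[3-bromo-4-(methoxymethoxy)phenyl]methylidene}-3-(3,5-dibromo-4-methoxybenzoyl)furan-2(5H)-one F4. Reduction of F4 with catecholborane and the B-methyl oxazaborolidine derived from diphenylprolinol (enantiomer chosen for the S alcohol, toluene, −78 °C) gives 14, which then needs only the MOM removal of step 7. Here the ring is closed first and the stereocentre is set afterwards by reagent control.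

Step 5 is the second risk. The anhydrous isomerisation may stall, or the enolate may be C-acylated. The fallback sets out from 5 and comes back at 11. Epoxide 5 is isomerised with aqueous NaOH in EtOH and the neutral enol (Z)-1,3-bis[3-bromo-4-(methoxymethoxy)phenyl]-2-hydroxyprop-2-en-1-one F5 (same structure as F1) is isolated and purified. F5 is then esterified with acid 8 by carbodiimide coupling (EDC·HCl, DMAP, CH2Cl2, 0 °C → rt) to give 11. This replaces enolate trapping by acid chloride 9 with coupling of the neutral enol and the free acid.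

Step 7 is the third risk. The allylic, benzylic carbinol formed on dehydration may ionise under acid and racemise or be substituted. The fallback sets out from 13 and comes back at 15. Diol 13 is dehydrated with PPTS (cat.) in CH2Cl2 at 0 °C and 14 is isolated. The MOM ethers are then exchanged without Brønsted acid using TMSOTf and 2,2′-bipyridyl in CH2Cl2 at 0 °C, giving the tris-silyl ether (5Z)-4-[3-bromo-4-(trimethylsilyloxy)phenyl]-5-{[3-bromo-4-(trimethylsilyloxy)phenyl]methylidene}-3-[(S)-(3,5-dibromo-4-methoxyphenyl)(trimethylsilyloxy)methyl]furan-2(5H)-one F6. Hydrolysis of F6 in aqueous MeOH at rt gives 15.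

**Further compounds**
F1 | step 6 | (Z)-1,3-bis[3-bromo-4-(methoxymethoxy)phenyl]-2-hydroxyprop-2-en-1-one | O/C(=C\c1ccc(OCOC)c(Br)c1)C(=O)c2ccc(OCOC)c(Br)c2
F2 | step 6 | tert-butyl 3-(3,5-dibromo-4-methoxyphenyl)-3-oxopropanoate | COc1c(Br)cc(C(=O)CC(=O)OC(C)(C)C)cc1Br
F3 | step 6 | (Z)-1,3-bis[3-bromo-4-(methoxymethoxy)phenyl]-3-oxoprop-1-en-2-yl 3-(3,5-dibromo-4-methoxyphenyl)-3-oxopropanoate | COc1c(Br)cc(C(=O)CC(=O)O/C(=C\c2ccc(OCOC)c(Br)c2)C(=O)c3ccc(OCOC)c(Br)c3)cc1Br
F4 | step 6 | (5Z)-4-[3-bromo-4-(methoxymethoxy)phenyl]-5-{[3-bromo-4-(methoxymethoxy)phenyl]methylidene}-3-(3,5-dibromo-4-methoxybenzoyl)furan-2(5H)-one | COc1c(Br)cc(C(=O)C2=C(c3ccc(OCOC)c(Br)c3)/C(=C/c4ccc(OCOC)c(Br)c4)OC2=O)cc1Br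
F5 | step 5 | (Z)-1,3-bis[3-bromo-4-(methoxymethoxy)phenyl]-2-hydroxyprop-2-en-1-one | O/C(=C\c1ccc(OCOC)c(Br)c1)C(=O)c2ccc(OCOC)c(Br)c2
F6 | step 7 | (5Z)-4-[3-bromo-4-(trimethylsilyloxy)phenyl]-5-{[3-bromo-4-(trimethylsilyloxy)phenyl]methylidene}-3-[(S)-(3,5-dibromo-4-methoxyphenyl)(trimethylsilyloxy)methyl]furan-2(5H)-one | COc1c(Br)cc([C@H](O[Si](C)(C)C)C2=C(c3ccc(O[Si](C)(C)C)c(Br)c3)/C(=C/c4ccc(O[Si](C)(C)C)c(Br)c4)OC2=O)cc1Br
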